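**Plan**

1. Numbering follows the labdanes: ring A = C1–C5 and C10, ring B = C5–C10; C4 carries two methyls, C8 and C10 one each; the side chain is C11–C16 (methyl on C13, carbinol C15, lactone O–CH = C16).
2. Cuts: C15–C16 (vinylogous Mukaiyama aldol), C14–C15 and the C13 methyl (carboalumination of a terminal alkyne), C11–C12 and C9–C11 (propargyl conjugate addition to a 9-methylene-8-ketone), the C8 methyl, and the decalin at C2–C3, C5–C10 and C7–C8 into phosphonium salt 5 (C8, C9, C10, C1, C2) and keto aldehyde 7 (C3–C7).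
3. Enabling feature: C5 lies between the quaternary C4 and the oxygen-bearing C6, and C6/C8 are 1,3-dioxygenated. With C6 as a ketone, C5 and C7 are enolate carbons, C3 is a non-enolisable aldehyde carbon, C10 is the β-carbon of an enoate and C8 its ester carbon.
4. Forward: one flask joins 5 and 7 by Wittig olefination (C2=C3), closes ring A by Michael addition C5→C10 and ring B by Claisen condensation C7→C8. Then follow hydrogenation, 1,3-carbonyl transposition, the side chain at C9, the methyl at C8, the two ring-B hydroxyls, the enal and last the butenolide.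
5. Stereochemistry: C10 (with C5 trans) is formed racemic and resolved as the (−)-menthyl vinylogous ester that the transposition needs anyway. C9 comes from α-face protonation of an enolate, C8 from α-face epoxidation of the 7-en-6-one, C6 from thermodynamic reduction, C13=C14 (E) from syn-carboalumination, and C15/C16 from a titanium–BINOL catalyst.

Key step: step 5

Remark: compounds 10–12 are racemic; their SMILES show the enantiomer that is carried on after step 7.

Step 1
Reactants: 1 but-3-yn-1-ol
Product: 3 ethyl (2E)-5-hydroxy-3-methylpent-2-enoate, via alkenylalane 2 (not isolated)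
Conditions: Me3Al (3 equiv), Cp2ZrCl2 (0.25 equiv), CH2Cl2, 0 °C → rt; then ClCO2Et, 0 °C → rt; aq. HCl
Reagents that add atoms: trimethylaluminium, C[Al](C)C; ethyl chloroformate, CCOC(=O)Cl
Why: Zirconium-catalysed syn-carboalumination (Negishi) should put the methyl on the internal and aluminium on the terminal alkyne carbon, and acylation of the alkenylalane with retention fixes the E-enoate (no stereocentre is formed).

Step 2
Reactants: 3 ethyl (2E)-5-hydroxy-3-methylpent-2-enoate
Product: 4 ethyl (2E)-5-iodo-3-methylpent-2-enoate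
Conditions: I2, PPh3, imidazole, CH2Cl2, 0 °C → rt
Reagents that add atoms: iodine, II
Why: Appel iodination, an SN2 displacement of the alkoxyphosphonium ion at the primary carbon.

Step 3
Reactants: 4 ethyl (2E)-5-iodo-3-methylpent-2-enoate
Product: 5 [(3E)-5-ethoxy-3-methyl-5-oxopent-3-en-1-yl]triphenylphosphonium iodide
Conditions: PPh3, MeCN, 80 °C
Reagents that add atoms: triphenylphosphine, c1ccc(cc1)P(c1ccccc1)c1ccccc1
Why: SN2 quaternisation of triphenylphosphine by the primary iodide.

Step 4
Reactants: 6 2,2-dimethylpent-4-enal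
Product: 7 2,2-dimethyl-4-oxopentanal
Conditions: PdCl2 (10 mol%), CuCl (1 equiv), O2 (1 atm), DMF–H2O, rt
Reagents that add atoms: water, O (source of the ketone oxygen; O2 is the terminal oxidant)
Why: Tsuji–Wacker oxidation, in which Markovnikov hydroxypalladation of the terminal alkene should give the methyl ketone while the neopentyl aldehyde stays untouched.

Step 5
Reactants: 5 [(3E)-5-ethoxy-3-methyl-5-oxopent-3-en-1-yl]triphenylphosphonium iodide; 7 2,2-dimethyl-4-oxopentanal
Product: 11 rac-trans-4a,8,8-trimethyl-4a,5,8,8a-tetrahydronaphthalene-1,3(2H,4H)-dione (labdane positions: 4,4,10-trimethyl-Δ2-decalin-6,8-dione; 5α-H/10β-CH3 in the enantiomer drawn), via phosphonium ylide 8 (not isolated), via Z-dienoate 9 (not isolated), via cyclohexenyl keto ester 10 (not isolated)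
Conditions: 5, KN(SiMe3)2 (1.0 equiv), THF, −78 °C; 7, −78 → 0 °C; then KOt-Bu (2.5 equiv), t-BuOH–THF, 0 → 45 °C; 1 M HCl
Reagents that add atoms: none
Why: Deprotonation of 5 gives the non-stabilised ylide 8, which adds to the hindered, non-enolisable aldehyde of 7 and collapses through the oxaphosphetane to the Z-alkene 9 (C2=C3); tert-butoxide then equilibrates the ketone enolates, the C5 enolate adds to C10 of the β,β-disubstituted enoate to close ring A, and the C7 enolate acylates the ester to close ring B as the β-diketonate. The closest known reaction types are the Z-selective Wittig olefination of a non-stabilised ylide and the intramolecular Michael–Claisen (Dieckmann-type) sequence that turns a ketone and an enoate into a cyclohexane-1,3-dione. Ring A closes by a 6-exo-trig Michael addition and ring B by a 6-exo-trig Claisen acylation. C10 (quaternary) and C5 are the new stereocentres: with no resident stereocentre the pair forms as a racemate, the trans relation should follow from a chair-like closure with the acetyl group and the acetate arm both equatorial, and C5 stays correctable because it is α to the C6 carbonyl. The step needs attack of the ylide on the aldehyde and not on the ketone or the enoate (aldehyde olefination is much faster at −78 °C, and the E-geometry of 5 holds the ester away from the ylide), a Z-alkene (the only geometry that lets C5 reach C10), and closure through C5 and not C7 (C7 would need an eight-membered ring, and irreversible diketonate formation drains the equilibrium).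

Step 6
Reactants: 11 rac-trans-4a,8,8-trimethyl-4a,5,8,8a-tetrahydronaphthalene-1,3(2H,4H)-dione
Product: 12 rac-trans-4a,8,8-trimethyl-4a,5,6,7,8,8a-hexahydronaphthalene-1,3(2H,4H)-dione (4,4,10-trimethyl-trans-decalin-6,8-dione)
Conditions: H2 (1 atm), Pd/C (10%), EtOAc, rt
Reagents that add atoms: none
Why: Heterogeneous hydrogenation should saturate the isolated cis-disubstituted C2=C3 alkene while the enolised β-diketone is left alone; no stereocentre is formed.

Step 7
Reactants: 12 rac-trans-4a,8,8-trimethyl-4a,5,6,7,8,8a-hexahydronaphthalene-1,3(2H,4H)-dione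
Product: 13 3-{[(1R,2S,5R)-5-methyl-2-(propan-2-yl)cyclohexyl]oxy}-4a,8,8-trimethyl-4a,5,6,7,8,8a-hexahydronaphthalen-1(4H)-one, single diastereomer with 5α-H/10β-CH3 (8-menthyloxy-4,4,10-trimethyl-trans-decal-7-en-6-one)
Conditions: (−)-menthol, p-TsOH (5 mol%), toluene, reflux, Dean–Stark; separation of the diastereomers by crystallisation or chromatography
Reagents that add atoms: (−)-menthol, CC(C)[C@@H]1CC[C@@H](C)C[C@H]1O
Why: Acid-catalysed enol etherification should occur at the less hindered C8 carbonyl (C6 is flanked by C5 and the gem-dimethyl group), the acid equilibrates C5 to the trans ring fusion, and the menthyl group turns the two enantiomers into separable diastereomers (classical resolution, which fixes the absolute configuration of C10 and C5).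

Step 8
Reactants: 13 menthyl vinylogous ester
Product: 15 5,5,8a-trimethyl-4a,5,6,7,8,8a-hexahydronaphthalen-2(1H)-one with 4a-H α and 8a-CH3 β (4,4,10-trimethyl-trans-decal-6-en-8-one), via allylic alcohol 14 (not isolated)
Conditions: LiAlH4, Et2O, 0 °C; then 1 M HCl, THF, rt
Reagents that add atoms: water, O
Why: Stork–Danheiser 1,3-carbonyl transposition, in which 1,2-reduction of the vinylogous ester carbonyl and acid hydrolysis of the enol ether with loss of water should give the transposed enone and release menthol.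

Step 9
Reactants: 15 4,4,10-trimethyl-trans-decal-6-en-8-one
Product: 18 9-methylidene-4,4,10-trimethyl-trans-decal-6-en-8-one, via Mannich base 16 (not isolated), via ammonium iodide 17 (not isolated)
Conditions: LiN(i-Pr)2, THF, −78 °C; CH2=NMe2+ I−, −78 °C → rt; MeI, CH2Cl2–MeOH; DBU, rt
Reagents that add atoms: N,N-dimethylmethyleneiminium iodide (Eschenmoser's salt), C=[N+](C)C.[I-]
Why: Eschenmoser methylenation, in which the kinetic cross-conjugated enolate (C9 is the only enolisable α-carbon) undergoes a Mannich reaction and the quaternised amine eliminates to the exocyclic enone.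

Step 10
Reactants: 18 9-methylidene-4,4,10-trimethyl-trans-decal-6-en-8-one
Product: 19 9β-(but-3-yn-1-yl)-4,4,10-trimethyl-trans-decal-6-en-8-one (9α-H)
Conditions: CH2=C=CHSnBu3 (1.5 equiv), TiCl4 (1.1 equiv), CH2Cl2, −78 °C; aq. NH4Cl at −78 °C
Reagents that add atoms: tributyl(propa-1,2-dien-1-yl)stannane, C=C=C[Sn](CCCC)(CCCC)CCCC
Why: Lewis-acid-mediated SE2′ conjugate addition of the allenylstannane (Hosomi–Sakurai type) should deliver a propargyl group to the unhindered exocyclic methylene carbon, and kinetic protonation of the titanium enolate from the α-face, anti to the axial C10 methyl, sets C9 with the side chain β.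

Step 11
Reactants: 19 9β-(but-3-yn-1-yl)-4,4,10-trimethyl-trans-decal-6-en-8-one
Product: 20 9β-(but-3-yn-1-yl)-4,4,8,10-tetramethyl-trans-decal-6-en-8-ol (8α-CH3/8β-OH expected; this configuration is erased in step 12)
Conditions: MeLi (3 equiv), CeCl3 (3 equiv), THF, −78 °C
Reagents that add atoms: methyllithium, [Li]C
Why: 1,2-Addition of the weakly basic organocerium reagent to the enone carbonyl should install the C8 methyl without enolising and epimerising C9.

Step 12
Reactants: 20 9β-(but-3-yn-1-yl)-4,4,8,10-tetramethyl-trans-decal-6-en-8-ol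
Product: 21 9β-(but-3-yn-1-yl)-4,4,8,10-tetramethyl-trans-decal-7-en-6-one
Conditions: C5H5NH[CrO3Cl] (pyridinium chlorochromate, 2 equiv), 4 Å sieves, CH2Cl2, rt
Reagents that add atoms: pyridinium chlorochromate, [O-][Cr](=O)(=O)Cl.c1cc[nH+]cc1
Why: Babler–Dauben oxidative transposition, in which the chromate ester of the tertiary allylic alcohol undergoes a [3,3]-shift and oxidation to the 8-methyl-7-en-6-one.

Step 13
Reactants: 21 9β-(but-3-yn-1-yl)-4,4,8,10-tetramethyl-trans-decal-7-en-6-one
Product: 22 7α,8α-epoxy-9β-(but-3-yn-1-yl)-4,4,8β,10-tetramethyl-trans-decalin-6-one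
Conditions: 30% H2O2, NaOH, MeOH, 0 °C
Reagents that add atoms: hydrogen peroxide, OO
Why: Weitz–Scheffer nucleophilic epoxidation, in which hydroperoxide should add to C8 from the α-face, opposite the axial C10 methyl and the β side chain, so that the C8–O bond is α and the C8 methyl β.

Step 14
Reactants: 22 7α,8α-epoxy-9β-(but-3-yn-1-yl)-4,4,8β,10-tetramethyl-trans-decalin-6-one
Product: 24 9β-(but-3-yn-1-yl)-4,4,8β,10-tetramethyl-trans-decalin-6α,8α-diol, via hydroxy ketone 23 (not isolated)
Conditions: SmI2 (2.5 equiv), THF–MeOH, −90 °C; then SmI2 (3 equiv), H2O, Et3N, 0 °C → rt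
Reagents that add atoms: none
Why: SmI2 cleaves the Cα–O bond of the α,β-epoxy ketone to the β-hydroxy ketone, and further electron transfer with water and amine should reduce the C6 ketyl to the equatorial 6α-alcohol, the thermodynamically preferred epimer because a 6β-hydroxyl would be 1,3-diaxial to the C4β and C10 methyls.

Step 15
Reactants: 24 9β-(but-3-yn-1-yl)-4,4,8β,10-tetramethyl-trans-decalin-6α,8α-diol
Product: 26 (2E)-5-(6α,8α-dihydroxy-4,4,8β,10-tetramethyl-trans-decalin-9β-yl)-3-methylpent-2-en-1-ol, via alkenylalane 25 (not isolated)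
Conditions: Me3Al (5 equiv), Cp2ZrCl2 (0.5 equiv), CH2Cl2, 0 °C → rt; n-BuLi, THF, −78 °C; (CH2O)n, → rt; aq. Rochelle salt
Reagents that add atoms: trimethylaluminium, C[Al](C)C; formaldehyde (as paraformaldehyde), C=O
Why: Negishi carboalumination (syn addition, methyl to C13) and hydroxymethylation of the alkenylalanate with retention should give the E-trisubstituted allylic alcohol, the two alkoxides only consuming reagent.

Step 16
Reactants: 26 (2E)-5-(6α,8α-dihydroxy-4,4,8β,10-tetramethyl-trans-decalin-9β-yl)-3-methylpent-2-en-1-ol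
Product: 27 (2E)-5-(6α,8α-dihydroxy-4,4,8β,10-tetramethyl-trans-decalin-9β-yl)-3-methylpent-2-enal
Conditions: MnO2 (20 equiv), CH2Cl2, rt
Reagents that add atoms: none
Why: MnO2 oxidises only the primary allylic alcohol and leaves the secondary and tertiary alcohols and the alkene geometry untouched.

Step 17
Reactants: 28 4-methylfuran-2(5H)-one
Product: 29 trimethyl[(4-methylfuran-2-yl)oxy]silane
Conditions: Me3SiOSO2CF3, Et3N, Et2O, 0 °C
Reagents that add atoms: trimethylsilyl trifluoromethanesulfonate, C[Si](C)(C)OS(=O)(=O)C(F)(F)F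
Why: Soft enolisation and O-silylation of the butenolide give the aromatic 2-silyloxyfuran.

Step 18
Reactants: 27 (2E)-5-(6α,8α-dihydroxy-4,4,8β,10-tetramethyl-trans-decalin-9β-yl)-3-methylpent-2-enal; 29 trimethyl[(4-methylfuran-2-yl)oxy]silane
Product: 32 (5S)-5-[(1S,2E)-5-[(1R,2R,4S,4aS,8aS)-2,4-dihydroxy-2,5,5,8a-tetramethyldecahydronaphthalen-1-yl]-1-hydroxy-3-methylpent-2-en-1-yl]-4-methylfuran-2(5H)-one, via bis(trimethylsilyl) ether 30 (not isolated), via silylated aldol adduct 31 (not isolated)
Conditions: (Me3Si)2NH, Me3SiCl (cat.), CH2Cl2, rt, then evaporation; 29 (2 equiv), Ti(Oi-Pr)4/(R)-BINOL (20 mol%), Et2O, −20 °C; 1 M HCl, THF, 0 °C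
Reagents that add atoms: none
Why: Vinylogous Mukaiyama aldol reaction: the silyloxyfuran attacks through its C5 on the enal carbonyl held by the chiral titanium–BINOL complex, the open transition state of the Lewis-acid-mediated addition is expected to favour the threo adduct, and the ligand enantiomer that shields the Si face of the aldehyde (taken here as (R)-BINOL; its mirror image would be used if the sense proved opposite) sets C15 and C16 as S,S, while transient silylation keeps the two hydroxyls off the catalyst and mild acid removes all silyl groups.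

**Compound list**

1 | but-3-yn-1-ol | C#CCCO | starting material
2 | dimethyl[(1E)-4-[(dimethylalumanyl)oxy]-2-methylbut-1-en-1-yl]alumane | C/C(CCO[Al](C)C)=C\[Al](C)C | intermediate
3 | ethyl (2E)-5-hydroxy-3-methylpent-2-enoate | CCOC(=O)/C=C(\C)CCO | intermediate
4 | ethyl (2E)-5-iodo-3-methylpent-2-enoate | CCOC(=O)/C=C(\C)CCI | intermediate
5 | [(3E)-5-ethoxy-3-methyl-5-oxopent-3-en-1-yl]triphenylphosphonium iodide | CCOC(=O)/C=C(\C)CC[P+](c1ccccc1)(c1ccccc1)c1ccccc1.[I-] | intermediate
6 | 2,2-dimethylpent-4-enal | C=CCC(C)(C)C=O | starting material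
7 | 2,2-dimethyl-4-oxopentanal | CC(=O)CC(C)(C)C=O | intermediate
8 | ethyl (2E)-3-methyl-5-(triphenyl-λ5-phosphanylidene)pent-2-enoate | CCOC(=O)/C=C(\C)CC=P(c1ccccc1)(c1ccccc1)c1ccccc1 | intermediate
9 | ethyl (2E,5Z)-3,7,7-trimethyl-9-oxodeca-2,5-dienoate | CCOC(=O)/C=C(\C)C/C=C\C(C)(C)CC(C)=O | intermediate
10 | ethyl rac-2-(6-acetyl-1,5,5-trimethylcyclohex-3-en-1-yl)acetate, acetyl trans to the acetate arm | CCOC(=O)C[C@@]1(C)CC=CC(C)(C)[C@@H]1C(C)=O | intermediate
11 | rac-trans-4a,8,8-trimethyl-4a,5,8,8a-tetrahydronaphthalene-1,3(2H,4H)-dione | C1[C@@]2(C)CC=CC(C)(C)[C@@H]2C(=O)CC1=O | intermediate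
12 | rac-trans-4a,8,8-trimethyl-4a,5,6,7,8,8a-hexahydronaphthalene-1,3(2H,4H)-dione | C1[C@@]2(C)CCCC(C)(C)[C@@H]2C(=O)CC1=O | intermediate
13 | 3-{[(1R,2S,5R)-5-methyl-2-(propan-2-yl)cyclohexyl]oxy}-4a,8,8-trimethyl-4a,5,6,7,8,8a-hexahydronaphthalen-1(4H)-one, 5α-H/10β-CH3 diastereomer | C1[C@@]2(C)CCCC(C)(C)[C@@H]2C(=O)C=C1O[C@@H]1C[C@H](C)CC[C@H]1C(C)C | intermediate
14 | the allylic alcohol from 13 (6β-OH expected), 3-(menthyloxy)-4a,8,8-trimethyl-1,4,4a,5,6,7,8,8a-octahydronaphthalen-1-ol | C1[C@@]2(C)CCCC(C)(C)[C@@H]2[C@H](O)C=C1O[C@@H]1C[C@H](C)CC[C@H]1C(C)C | intermediate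
15 | 5,5,8a-trimethyl-4a,5,6,7,8,8a-hexahydronaphthalen-2(1H)-one, 4a-H α/8a-CH3 β (4,4,10-trimethyl-trans-decal-6-en-8-one) | C1[C@@]2(C)CCCC(C)(C)[C@@H]2C=CC1=O | intermediate
16 | 9α-[(dimethylamino)methyl]-4,4,10-trimethyl-trans-decal-6-en-8-one | CN(C)C[C@H]1[C@@]2(C)CCCC(C)(C)[C@@H]2C=CC1=O | intermediate
17 | trimethyl[(4,4,10-trimethyl-8-oxo-trans-decal-6-en-9α-yl)methyl]ammonium iodide | C[N+](C)(C)C[C@H]1[C@@]2(C)CCCC(C)(C)[C@@H]2C=CC1=O.[I-] | intermediate
18 | 9-methylidene-4,4,10-trimethyl-trans-decal-6-en-8-one | C=C1[C@@]2(C)CCCC(C)(C)[C@@H]2C=CC1=O | intermediate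
19 | 9β-(but-3-yn-1-yl)-4,4,10-trimethyl-trans-decal-6-en-8-one | C#CCC[C@@H]1[C@@]2(C)CCCC(C)(C)[C@@H]2C=CC1=O | intermediate
20 | 9β-(but-3-yn-1-yl)-4,4,8,10-tetramethyl-trans-decal-6-en-8-ol (8α-CH3/8β-OH) | C#CCC[C@@H]1[C@@]2(C)CCCC(C)(C)[C@@H]2C=C[C@]1(C)O | intermediate
21 | 9β-(but-3-yn-1-yl)-4,4,8,10-tetramethyl-trans-decal-7-en-6-one | C#CCC[C@@H]1[C@@]2(C)CCCC(C)(C)[C@@H]2C(=O)C=C1C | intermediate
22 | 7α,8α-epoxy-9β-(but-3-yn-1-yl)-4,4,8β,10-tetramethyl-trans-decalin-6-one | C#CCC[C@@H]1[C@@]2(C)CCCC(C)(C)[C@@H]2C(=O)[C@H]3O[C@@]13C | intermediate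
23 | 9β-(but-3-yn-1-yl)-8α-hydroxy-4,4,8β,10-tetramethyl-trans-decalin-6-one | C#CCC[C@@H]1[C@@]2(C)CCCC(C)(C)[C@@H]2C(=O)C[C@@]1(C)O | intermediate
24 | 9β-(but-3-yn-1-yl)-4,4,8β,10-tetramethyl-trans-decalin-6α,8α-diol | C#CCC[C@@H]1[C@@]2(C)CCCC(C)(C)[C@@H]2[C@@H](O)C[C@@]1(C)O | intermediate
25 | (E)-alkenylalane from 24 with both hydroxyls as dimethylaluminium alkoxides | C/C(CC[C@@H]1[C@@]2(C)CCCC(C)(C)[C@@H]2[C@@H](O[Al](C)C)C[C@@]1(C)O[Al](C)C)=C\[Al](C)C | intermediate
26 | (2E)-5-(6α,8α-dihydroxy-4,4,8β,10-tetramethyl-trans-decalin-9β-yl)-3-methylpent-2-en-1-ol | OC/C=C(\C)CC[C@@H]1[C@@]2(C)CCCC(C)(C)[C@@H]2[C@@H](O)C[C@@]1(C)O | intermediate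
27 | (2E)-5-(6α,8α-dihydroxy-4,4,8β,10-tetramethyl-trans-decalin-9β-yl)-3-methylpent-2-enal | O=C/C=C(\C)CC[C@@H]1[C@@]2(C)CCCC(C)(C)[C@@H]2[C@@H](O)C[C@@]1(C)O | intermediate
28 | 4-methylfuran-2(5H)-one | CC1=CC(=O)OC1 | starting material
29 | trimethyl[(4-methylfuran-2-yl)oxy]silane | Cc1coc(O[Si](C)(C)C)c1 | intermediate
30 | 6,8-bis(trimethylsilyl) ether of 27 | O=C/C=C(\C)CC[C@@H]1[C@@]2(C)CCCC(C)(C)[C@@H]2[C@@H](O[Si](C)(C)C)C[C@@]1(C)O[Si](C)(C)C | intermediate
31 | 6,8,15-tris(trimethylsilyl) ether of 32 | CC1=CC(=O)O[C@@H]1[C@@H](O[Si](C)(C)C)/C=C(\C)CC[C@@H]1[C@@]2(C)CCCC(C)(C)[C@@H]2[C@@H](O[Si](C)(C)C)C[C@@]1(C)O[Si](C)(C)C | intermediate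
32 | (5S)-5-[(1S,2E)-5-[(1R,2R,4S,4aS,8aS)-2,4-dihydroxy-2,5,5,8a-tetramethyldecahydronaphthalen-1-yl]-1-hydroxy-3-methylpent-2-en-1-yl]-4-methylfuran-2(5H)-one | CC1=CC(=O)O[C@@H]1[C@@H](O)/C=C(\C)CC[C@@H]1[C@@]2(C)CCCC(C)(C)[C@@H]2[C@@H](O)C[C@@]1(C)O | target

**Step count**

Total step count: 18. Longest linear sequence: 16 steps (steps 1–3, 5–16 and 18).

**Steps most likely to fail**

Step 5. The ylide may lose triphenylphosphine by β-elimination before it meets the aldehyde, because the C1 hydrogens are vinylogously acidified by the ester; this would give a dienoate instead of the Wittig product. The fallback sets out from 7 and avoids any ylide. Seyferth–Gilbert homologation with the Ohira–Bestmann reagent (K2CO3, MeOH) would give 4,4-dimethylhex-5-yn-2-one F1. Copper-catalysed coupling of this terminal alkyne with commercial ethyl (2E)-4-bromo-3-methylbut-2-enoate (CuI, K2CO3, NaI, DMF) would give ethyl (2E)-3,7,7-trimethyl-9-oxodec-2-en-5-ynoate F2. Semihydrogenation over Pd/CaCO3 poisoned with Pb(OAc)2 and quinoline (Lindlar) would give 9, which is cyclised with KOt-Bu as in the second half of step 5 and comes back to the route at 11.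

Step 10. The stannane may transfer its allenyl instead of its propargyl terminus, or add 1,2 to the ketone, so that the butynyl chain is not installed cleanly. The fallback sets out from 18. Hosomi–Sakurai conjugate allylation (allyltrimethylsilane, TiCl4, CH2Cl2, −78 °C, with the same α-face protonation) would give 9β-(but-3-en-1-yl)-4,4,10-trimethyl-trans-decal-6-en-8-one F3. Selective oxidative cleavage of the terminal alkene (OsO4 cat., NaIO4, 2,6-lutidine, dioxane–H2O) would give 3-(4,4,10-trimethyl-8-oxo-trans-decal-6-en-9β-yl)propanal F4. Ohira–Bestmann homologation (K2CO3, MeOH) then comes back to the route at 19.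

Step 14. Thermodynamic control in the ketone reduction may be incomplete, so that the axial 6β-alcohol forms alongside or instead of the 6α-alcohol. The fallback sets out from 23, isolated after the first SmI2 stage. NaBH4 (MeOH, 0 °C) would give, by α-face hydride attack, 9β-(but-3-yn-1-yl)-4,4,8β,10-tetramethyl-trans-decalin-6β,8α-diol F5. Meerwein–Ponndorf–Verley/Oppenauer equilibration (Al(Oi-Pr)3, i-PrOH, a little acetone, toluene, reflux) would epimerise the carbinol centre to the equatorial alcohol and come back to the route at 24.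

Further compounds
F1 | step 5 | 4,4-dimethylhex-5-yn-2-one | CC(=O)CC(C)(C)C#C
F2 | step 5 | ethyl (2E)-3,7,7-trimethyl-9-oxodec-2-en-5-ynoate | CCOC(=O)/C=C(\C)CC#CC(C)(C)CC(C)=O
F3 | step 10 | 9β-(but-3-en-1-yl)-4,4,10-trimethyl-trans-decal-6-en-8-one | C=CCC[C@@H]1[C@@]2(C)CCCC(C)(C)[C@@H]2C=CC1=O
F4 | step 10 | 3-(4,4,10-trimethyl-8-oxo-trans-decal-6-en-9β-yl)propanal | O=CCC[C@@H]1[C@@]2(C)CCCC(C)(C)[C@@H]2C=CC1=O
F5 | step 14 | 9β-(but-3-yn-1-yl)-4,4,8β,10-tetramethyl-trans-decalin-6β,8α-diol | C#CCC[C@@H]1[C@@]2(C)CCCC(C)(C)[C@@H]2[C@H](O)C[C@@]1(C)O
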